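**Remark on the structure (assumption):** the C3/C5 β-diketone of the target is a fast keto–enol system. The structure to be made is written as one enol form (C5 enol, C3 ketone), the route delivers the compound as its equilibrium mixture of tautomers, and 16 and 17 are drawn in that same form.

Chain numbering: C1 is the carbinol carbon on the 4-hydroxyphenyl ring (ring A), C7 the carbon on the 4-hydroxy-3-methoxyphenyl ring (ring B). TBS = tert-butyldimethylsilyl.

## Analysis of the target

Target 17 is an open-chain 1,7-diarylheptanoid with no ring other than the two benzene rings. It carries a secondary alcohol at C1, a β-diketone at C3/C5 (drawn as the C5 enol) and an (E) alkene at C6=C7. C1 is the only stereocentre, (S), so no relative configuration has to be controlled, but there is also no neighbouring centre to relay from, and the configuration must come from a reagent or catalyst. The C1 carbinol is benzylic to an electron-rich ring and β to the C3 carbonyl, so it can lose water to the fully conjugated dienone, undergo retro-aldol cleavage, or racemise through a quinone-methide-like cation. O1 is also δ to C5, so acid can close a six-membered ring onto C5 and dehydrate it to a 2,3-dihydropyran-4-one. The two phenols and the acidic, chelating diketone interfere with bases, organometallic reagents and Lewis-acidic metal catalysts. The central difficulty is that C1, C3 and C5 all sit at or near the carbonyl oxidation level, so an asymmetric reduction at C1 has to tell three C=O groups and a conjugated alkene apart. The strategy rests on the fact that the C3–C4–C5 dioxygenated unit can be stored in a 3,5-disubstituted isoxazole. Chain C3 becomes ring position 5 (bonded to the ring oxygen, carrying C2), chain C4 ring position 4, and chain C5 ring position 3 (bonded to nitrogen, carrying the C6=C7 styryl arm); in that form C1 is the only carbonyl, and it is an aryl ketone.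

## Retrosynthetic reasoning

17 ⇒ 16. The last bonds cut are the three O–Si bonds of 16. The phenols stay silylated to the end because free phenols would interfere with the chlorination and carbanion steps, and O1 stays silylated because a free O1 endangers the unveiled diketone. The forward reaction must remove two aryl silyl ethers and one secondary benzylic silyl ether without acid strong enough to dehydrate C1 and without base strong enough for retro-aldol cleavage.

16 ⇒ 15 ⇒ 14. The C5 oxygen of 16 is traced back to the amino group of the vinylogous amide 15, and that nitrogen back to the N–O bond of the isoxazole in 14. Cutting here, and not at a C–C bond of the diketone, means the 1,3-dicarbonyl exists only in the last two steps. The forward reactions are a reductive N–O scission that spares the C6=C7 alkene, then hydrolysis of the C5–N bond.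

14 ⇒ 13. The O1–Si bond is cut. A free O1 in 15 or 16 lies five atoms from C5, and the acid needed for hydrolysis would drive ring closure of O1 onto C5 and loss of the C5 heteroatom. Silylating O1 directly after the reduction costs one step, and the group leaves together with the other two at the end.

13 ⇒ 12. The C1–H bond is cut; this is the key disconnection. In 12, C1 is the sole carbonyl, flanked by ring A and a CH2 group, the substrate pattern for which catalytic transfer hydrogenation selects a face most reliably. The forward reaction must deliver hydride to one face of C1 and leave the N–O bond and the styrenyl alkene alone.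

12 ⇒ 8 + 10. The C1–C2 bond is cut. This divides the molecule into a ring-A acyl donor 10 with no α-hydrogen and a nucleophilic CH2 at position 5 of the isoxazole 8, the most acidic site of that ring system. The forward reaction is a lateral deprotonation followed by acylation, which must stop at the ketone.

8 ⇒ 7 ⇒ 3 + 4 (through 5 and 6). Two ring bonds are cut: chain C4–C5 and the bond from the ring oxygen to chain C3. The forward reaction is a [3+2] cycloaddition of nitrile oxide 6 to the enol ester 4, which acts as a propyne equivalent of fixed regiochemistry, followed by loss of the acetoxy group from 7 to aromatise. C5, C6, C7 and ring B come from 3; C2, C3 and C4 come from 4.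

3 ⇒ 2 ⇒ 1 and 10 ⇒ 9. These are functional-group operations only: C=N formation on the aldehyde and O-silylation of the two phenols, starting from the commercial compounds 1 and 9.

## Alternatives that were turned down

Alternative 1: The disconnection is at C4–C5. The forward key step is a decarboxylative Claisen condensation. The magnesium enolate–carboxylate of the β-keto acid (S)-5-(tert-butyldimethylsilyloxy)-5-[4-(tert-butyldimethylsilyloxy)phenyl]-3-oxopentanoic acid A2 would be acylated at its central carbon by the O-silylated feruloyl imidazolide A3 and decarboxylate to the tris-silyl diketone A1, the diketo tautomer of 16.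
- For it: the route is convergent and biomimetic, the diketone arises at the right oxidation level with no mask to remove, and A1 is one deprotection from 17. On step count after the key step it is stronger than the chosen route.
- Against it: the C1 stereocentre of A2 must be set by a separate asymmetric aldol or reduction, so the stereochemical problem is moved, not solved. A2 is prone to premature decarboxylation, and its enolate carries a β-silyloxy leaving group and can eliminate. A3 is a Michael acceptor, and O-acylation competes with C-acylation. The product is more acidic than the nucleophile, so part of the chiral fragment is spent as base.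
- Comparison: the chosen route makes its C–C bond between a stable heteroaryl carbanion and a non-enolisable ester, and sets C1 afterwards by a catalyst at the only reducible site.

Alternative 2: The disconnection is at both C2–C3 and C3–C4 around a C3 acyl-anion equivalent. Lithiated 2-(tert-butyldimethylsilyl)-1,3-dithiane A7 would open (R)-2-[4-(tert-butyldimethylsilyloxy)phenyl]oxirane A5 at its CH2; a 1,4-Brook shift would move silicon to O1; and the new dithiane anion would open the racemic styryl epoxide A6 at its CH2 to give the dithiane A4 as both C5 epimers.
- For it: it is a three-component coupling, the most convergent of the four strategies, and O1 is protected for free by the Brook shift. On convergence and bonds formed per flask it is stronger than the chosen route.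
- Against it: A5 is an electron-rich styrene oxide with a labile benzylic C–O bond, so benzylic attack and lithium-induced rearrangement would erode regiochemistry and enantiopurity. A6 is a vinyl epoxide conjugated to an electron-rich arene, so SN2′ opening competes. After the coupling, C5 (made as a stereocentre of no value) must be oxidised, and the dithiane must be removed with thiophilic divalent mercury salts or oxidants in the presence of an electron-rich styrene. That is at least three further steps, plus the synthesis of both epoxides.
- Comparison: the isoxazole mask of the chosen route is removed by a mild reductive N–O cleavage, with no redox detour at C5 and no thioacetal to hydrolyse.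

Alternative 3: No C–C bond is cut; the C1–O bond is traced back to the C1=C2 enone A9, in which C5 is carried as a triethylsilyl-protected carbinol. A chiral monovalent copper–boryl complex would add boron to C1, and oxidation of the C–B bond with retention in the same flask would give the (1S)-β-hydroxy ketone A8 as both C5 epimers.
- For it: it is a catalytic, late-stage reaction on the full carbon skeleton, and β-aryl enones are good substrates for this reaction class. In directness of setting C1 it equals the chosen key step.
- Against it: the diketone cannot be present, because two enone termini would be indistinguishable and the acidic enol would quench the boryl species. C5 is therefore carried at the wrong oxidation level. After the key step O1 must be protected, the C5 silyl group removed, the allylic alcohol oxidised and the molecule deprotected, which matches the endgame length of the chosen route without counting the aldol assembly of A9. A9 is a β-silyloxy ketone, and the alkoxide base of the borylation invites elimination to a cross-conjugated dienone. The 4-silyloxyphenyl enone is an electron-rich, slow acceptor, and the basic oxidative work-up invites retro-aldol cleavage of A8.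
- Comparison: the chosen route has the same late, catalyst-controlled stereochemistry but on a substrate with a single reducible group, and C3 and C5 emerge together at the correct oxidation level.

Key step: step 7

## Route

Step 1
Reactants: 1 coniferaldehyde, (E)-3-(4-hydroxy-3-methoxyphenyl)prop-2-enal
Product: 2 (E)-3-[4-(tert-butyldimethylsilyloxy)-3-methoxyphenyl]prop-2-enal
Conditions: TBSCl, imidazole, DMF, 0 °C to rt
Reagents that add atoms: tert-butyldimethylsilyl chloride, CC(C)(C)[Si](C)(C)Cl
Why: Silyl ether formation at the phenol; the conjugated aldehyde does not react, and the acidic O–H is removed before the chlorination and carbanion steps.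

Step 2
Reactants: 2 (E)-3-[4-(tert-butyldimethylsilyloxy)-3-methoxyphenyl]prop-2-enal
Product: 3 (1E,2E)-3-[4-(tert-butyldimethylsilyloxy)-3-methoxyphenyl]prop-2-enal oxime
Conditions: NH2OH·HCl, NaOAc, EtOH, rt
Reagents that add atoms: hydroxylamine hydrochloride, Cl.NO
Why: Oxime condensation; under acetate buffering, 1,2-addition to the aldehyde should outrun conjugate addition and the aryl silyl ether is stable. Either C=N isomer leads to the same nitrile oxide.

Step 3
Reactants: 3 (1E,2E)-3-[4-(tert-butyldimethylsilyloxy)-3-methoxyphenyl]prop-2-enal oxime; 4 isopropenyl acetate (excess)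
Product: 7 racemic 3-[(E)-2-(4-tert-butyldimethylsilyloxy-3-methoxyphenyl)ethenyl]-5-methyl-4,5-dihydroisoxazol-5-yl acetate, via hydroximoyl chloride 5 (not isolated), via nitrile oxide 6 (not isolated)
Conditions: NCS, DMF, rt; then 4 (8 equiv), Et3N (slow addition), 0 °C to rt
Reagents that add atoms: none
Why: Chlorination of the aldoxime gives 5, which loses HCl to the amine to give 6; a Huisgen 1,3-dipolar cycloaddition to the enol ester follows, with the dipole oxygen bonding to the substituted alkene carbon as is general for nitrile oxides, so methyl and acetoxy end at ring position 5. Slow base addition and excess 4 keep 6 dilute and suppress its dimerisation. The new quaternary centre is racemic and is destroyed in step 4.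

Step 4
Reactants: 7 racemic 3-[(E)-2-(4-tert-butyldimethylsilyloxy-3-methoxyphenyl)ethenyl]-5-methyl-4,5-dihydroisoxazol-5-yl acetate
Product: 8 3-[(E)-2-(4-tert-butyldimethylsilyloxy-3-methoxyphenyl)ethenyl]-5-methylisoxazole
Conditions: p-TsOH·H2O (cat.), toluene, 80 °C
Reagents that add atoms: none
Why: Acid-promoted 1,2-elimination of acetic acid from the 5-acetoxy-4,5-dihydroisoxazole, driven by aromatisation; the enol ester thereby serves as a propyne equivalent that fixes the methyl group at position 5.

Step 5
Reactants: 9 methyl 4-hydroxybenzoate
Product: 10 methyl 4-(tert-butyldimethylsilyloxy)benzoate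
Conditions: TBSCl, imidazole, DMF, rt
Reagents that add atoms: tert-butyldimethylsilyl chloride, CC(C)(C)[Si](C)(C)Cl
Why: Silyl ether formation at the phenol, as in step 1; it removes the proton that would otherwise consume the carbanion of step 6.

Step 6
Reactants: 8 3-[(E)-2-(4-tert-butyldimethylsilyloxy-3-methoxyphenyl)ethenyl]-5-methylisoxazole; 10 methyl 4-(tert-butyldimethylsilyloxy)benzoate
Product: 12 1-[4-(tert-butyldimethylsilyloxy)phenyl]-2-{3-[(E)-2-(4-tert-butyldimethylsilyloxy-3-methoxyphenyl)ethenyl]isoxazol-5-yl}ethanone, via 5-(lithiomethyl)isoxazole 11 (not isolated)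
Conditions: LiN(i-Pr)2 (2.2 equiv), THF, −78 °C; then 10, −78 to −40 °C; then sat. aq. NH4Cl
Reagents that add atoms: none
Why: Lateral lithiation of a 5-methylisoxazole; the methyl group at position 5 is the most acidic site of a 3,5-disubstituted isoxazole, and the non-nucleophilic amide base avoids addition to the styryl–C=N system. Carbanion 11 then undergoes a Claisen-type acylation with the non-enolisable ester 10; the second equivalent of base converts the more acidic product into its enolate, which blocks a second addition and is protonated on work-up.

Step 7
Reactants: 12 1-[4-(tert-butyldimethylsilyloxy)phenyl]-2-{3-[(E)-2-(4-tert-butyldimethylsilyloxy-3-methoxyphenyl)ethenyl]isoxazol-5-yl}ethanone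
Product: 13 (S)-1-[4-(tert-butyldimethylsilyloxy)phenyl]-2-{3-[(E)-2-(4-tert-butyldimethylsilyloxy-3-methoxyphenyl)ethenyl]isoxazol-5-yl}ethanol
Conditions: RuCl(p-cymene)[(S,S)-TsDPEN] (2 mol%), HCO2H/Et3N (5:2), DMF, 30 °C
Reagents that add atoms: none
Why: The 16-electron ruthenium amide formed from the precatalyst is converted by formate, with loss of CO2, into the 18-electron Ru–H/N–H species, which passes hydride to C1 and a proton to the carbonyl oxygen through a concerted six-membered outer-sphere transition state, so the substrate never binds the metal. The closest known reaction type is the Noyori asymmetric transfer hydrogenation of aryl alkyl and aryl heteroarylmethyl ketones with divalent ruthenium arene–sulfonyldiamine catalysts. No ring closes; one C–H bond and one stereocentre are formed. The stereocentre is controlled by the catalyst alone: the C–H/π contact between the p-cymene ligand and ring A places that ring next to the arene and the CH2–isoxazole arm away from it, so the (S,S) ligand should deliver hydride to the Re face of C1 as it does with acetophenone, and because aryl outranks CH2 in both cases the descriptor is (S). Chemoselectivity against three other reducible sites is secured by the substrate: C3 and C5 are locked in the aromatic isoxazole and are not carbonyls, the N–O bond is inert to this non-hydrogenolytic metal hydride, and the unpolarised C6=C7 alkene does not accept hydride from a bifunctional catalyst of this kind. The irreversible formate donor is preferred to 2-propanol because the electron-rich aryl ketone is a slow acceptor and its alcohol would otherwise re-oxidise and erode the selectivity. The acidity of C2–H is of no stereochemical consequence because C2 is not a stereocentre.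

Step 8
Reactants: 13 (S)-1-[4-(tert-butyldimethylsilyloxy)phenyl]-2-{3-[(E)-2-(4-tert-butyldimethylsilyloxy-3-methoxyphenyl)ethenyl]isoxazol-5-yl}ethanol
Product: 14 5-[(2S)-2-(tert-butyldimethylsilyloxy)-2-(4-tert-butyldimethylsilyloxyphenyl)ethyl]-3-[(E)-2-(4-tert-butyldimethylsilyloxy-3-methoxyphenyl)ethenyl]isoxazole
Conditions: TBSCl, imidazole, DMAP (cat.), DMF, rt
Reagents that add atoms: tert-butyldimethylsilyl chloride, CC(C)(C)[Si](C)(C)Cl
Why: Silyl ether formation at the secondary alcohol; the C1–O bond is not touched, so the (S) configuration is kept. The silyl group prevents O1 from closing onto C5 and steadies the benzylic carbinol while the diketone is unmasked.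

Step 9
Reactants: 14 5-[(2S)-2-(tert-butyldimethylsilyloxy)-2-(4-tert-butyldimethylsilyloxyphenyl)ethyl]-3-[(E)-2-(4-tert-butyldimethylsilyloxy-3-methoxyphenyl)ethenyl]isoxazole
Product: 15 (1S,4Z,6E)-5-amino-1-(tert-butyldimethylsilyloxy)-7-(4-tert-butyldimethylsilyloxy-3-methoxyphenyl)-1-(4-tert-butyldimethylsilyloxyphenyl)hepta-4,6-dien-3-one
Conditions: Mo(CO)6, MeCN/H2O, 80 °C
Reagents that add atoms: none
Why: Reductive cleavage of the isoxazole N–O bond by zerovalent molybdenum in wet acetonitrile gives the hydrogen-bonded (Z) β-amino enone; unlike hydrogenolysis over nickel or palladium, this reagent should leave the styrenyl alkene and the silyl ethers untouched.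

Step 10
Reactants: 15 (1S,4Z,6E)-5-amino-1-(tert-butyldimethylsilyloxy)-7-(4-tert-butyldimethylsilyloxy-3-methoxyphenyl)-1-(4-tert-butyldimethylsilyloxyphenyl)hepta-4,6-dien-3-one
Product: 16 (1S,6E)-1-(tert-butyldimethylsilyloxy)-5-hydroxy-7-(4-tert-butyldimethylsilyloxy-3-methoxyphenyl)-1-(4-tert-butyldimethylsilyloxyphenyl)hepta-4,6-dien-3-one (enol form of the 3,5-dione)
Conditions: aq. oxalic acid, THF, 0 °C to rt
Reagents that add atoms: water, O
Why: Hydrolysis of a primary vinylogous amide: protonation at C4 gives an iminium ion at C5 that takes up water and loses ammonia, leaving the β-diketone as its enol. With O1 silylated there is no internal nucleophile for C5, and a weak acid at low temperature is chosen to spare the benzylic silyl ether.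

Step 11
Reactants: 16 (1S,6E)-1-(tert-butyldimethylsilyloxy)-5-hydroxy-7-(4-tert-butyldimethylsilyloxy-3-methoxyphenyl)-1-(4-tert-butyldimethylsilyloxyphenyl)hepta-4,6-dien-3-one
Product: 17 (1S,6E)-1,5-dihydroxy-7-(4-hydroxy-3-methoxyphenyl)-1-(4-hydroxyphenyl)hepta-4,6-dien-3-one (enol form of the 3,5-dione), the target CNP0206527.1
Conditions: HF·pyridine, pyridine, THF, 0 °C to rt
Reagents that add atoms: none
Why: Fluoride-mediated cleavage of the three Si–O bonds (global desilylation); pyridine buffering keeps the medium only weakly acidic, which avoids the elimination and retro-aldol paths opened by basic fluoride and limits acid-driven dehydration. The C1–O bond is not broken, so the configuration is retained.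

## Compound list

1 | coniferaldehyde, (E)-3-(4-hydroxy-3-methoxyphenyl)prop-2-enal | COc1cc(/C=C/C=O)ccc1O | starting material
2 | (E)-3-[4-(tert-butyldimethylsilyloxy)-3-methoxyphenyl]prop-2-enal | COc1cc(/C=C/C=O)ccc1O[Si](C)(C)C(C)(C)C | intermediate
3 | (1E,2E)-3-[4-(tert-butyldimethylsilyloxy)-3-methoxyphenyl]prop-2-enal oxime | COc1cc(/C=C/C=N/O)ccc1O[Si](C)(C)C(C)(C)C | intermediate
4 | isopropenyl acetate | CC(=C)OC(C)=O | starting material
5 | (1Z,2E)-N-hydroxy-3-[4-(tert-butyldimethylsilyloxy)-3-methoxyphenyl]prop-2-enimidoyl chloride (not isolated) | COc1cc(/C=C/C(Cl)=N/O)ccc1O[Si](C)(C)C(C)(C)C | intermediate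
6 | (E)-3-[4-(tert-butyldimethylsilyloxy)-3-methoxyphenyl]prop-2-enenitrile oxide (not isolated) | COc1cc(/C=C/C#[N+][O-])ccc1O[Si](C)(C)C(C)(C)C | intermediate
7 | racemic 3-[(E)-2-(4-tert-butyldimethylsilyloxy-3-methoxyphenyl)ethenyl]-5-methyl-4,5-dihydroisoxazol-5-yl acetate | COc1cc(/C=C/C2=NOC(C)(OC(C)=O)C2)ccc1O[Si](C)(C)C(C)(C)C | intermediate
8 | 3-[(E)-2-(4-tert-butyldimethylsilyloxy-3-methoxyphenyl)ethenyl]-5-methylisoxazole | COc1cc(/C=C/c2cc(C)on2)ccc1O[Si](C)(C)C(C)(C)C | intermediate
9 | methyl 4-hydroxybenzoate | COC(=O)c1ccc(O)cc1 | starting material
10 | methyl 4-(tert-butyldimethylsilyloxy)benzoate | COC(=O)c1ccc(O[Si](C)(C)C(C)(C)C)cc1 | intermediate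
11 | 3-[(E)-2-(4-tert-butyldimethylsilyloxy-3-methoxyphenyl)ethenyl]-5-(lithiomethyl)isoxazole (not isolated) | COc1cc(/C=C/c2cc(C[Li])on2)ccc1O[Si](C)(C)C(C)(C)C | intermediate
12 | 1-[4-(tert-butyldimethylsilyloxy)phenyl]-2-{3-[(E)-2-(4-tert-butyldimethylsilyloxy-3-methoxyphenyl)ethenyl]isoxazol-5-yl}ethanone | COc1cc(/C=C/c2cc(CC(=O)c3ccc(O[Si](C)(C)C(C)(C)C)cc3)on2)ccc1O[Si](C)(C)C(C)(C)C | intermediate
13 | (S)-1-[4-(tert-butyldimethylsilyloxy)phenyl]-2-{3-[(E)-2-(4-tert-butyldimethylsilyloxy-3-methoxyphenyl)ethenyl]isoxazol-5-yl}ethanol | COc1cc(/C=C/c2cc(C[C@H](O)c3ccc(O[Si](C)(C)C(C)(C)C)cc3)on2)ccc1O[Si](C)(C)C(C)(C)C | intermediate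
14 | 5-[(2S)-2-(tert-butyldimethylsilyloxy)-2-(4-tert-butyldimethylsilyloxyphenyl)ethyl]-3-[(E)-2-(4-tert-butyldimethylsilyloxy-3-methoxyphenyl)ethenyl]isoxazole | COc1cc(/C=C/c2cc(C[C@H](O[Si](C)(C)C(C)(C)C)c3ccc(O[Si](C)(C)C(C)(C)C)cc3)on2)ccc1O[Si](C)(C)C(C)(C)C | intermediate
15 | (1S,4Z,6E)-5-amino-1-(tert-butyldimethylsilyloxy)-7-(4-tert-butyldimethylsilyloxy-3-methoxyphenyl)-1-(4-tert-butyldimethylsilyloxyphenyl)hepta-4,6-dien-3-one | COc1cc(/C=C/C(N)=C/C(=O)C[C@H](O[Si](C)(C)C(C)(C)C)c2ccc(O[Si](C)(C)C(C)(C)C)cc2)ccc1O[Si](C)(C)C(C)(C)C | intermediate
16 | (1S,6E)-1-(tert-butyldimethylsilyloxy)-5-hydroxy-7-(4-tert-butyldimethylsilyloxy-3-methoxyphenyl)-1-(4-tert-butyldimethylsilyloxyphenyl)hepta-4,6-dien-3-one (enol form of the 3,5-dione) | COc1cc(/C=C/C(O)=C\C(=O)C[C@H](O[Si](C)(C)C(C)(C)C)c2ccc(O[Si](C)(C)C(C)(C)C)cc2)ccc1O[Si](C)(C)C(C)(C)C | intermediate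
17 | (1S,6E)-1,5-dihydroxy-7-(4-hydroxy-3-methoxyphenyl)-1-(4-hydroxyphenyl)hepta-4,6-dien-3-one (enol form of the 3,5-dione), CNP0206527.1 | COc1cc(/C=C/C(O)=C\C(=O)C[C@H](O)c2ccc(O)cc2)ccc1O | target

## Step count and least certain steps

Total step count: 11. Longest linear sequence: 10 steps (steps 1 to 4 and 6 to 11, from 1); step 5 is a one-step branch from 9.

**Step 7 (key step).**
- Risk: hydride transfer to the electron-rich aryl ketone may be slow and stall before full conversion. The CH2–isoxazole arm is larger than methyl and may lower the facial discrimination. In the acidic formate medium the electron-rich benzylic carbinol may ionise, leading to formate ester formation, partial racemisation or elimination toward the conjugated alkene.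
- Fallback: a Corey–Bakshi–Shibata reduction, which uses a different reductant and a different control element. It sets out from 12, uses (R)-2-methyl-CBS-oxazaborolidine (catalytic) with catecholborane in toluene at −78 °C, and comes back at 13. The oxazaborolidine binds the carbonyl oxygen with ring A as the large group, which by analogy with acetophenone should again give the (S) alcohol, and the medium is non-acidic. No new compound is formed on this detour (F0).

**Step 6.**
- Risk: metalation may occur at ring position 4 instead of the methyl group, the lithiated ring may fragment, the base or carbanion may add to the styryl–C=N system, and proton transfer from the product ketone may quench the carbanion before acylation is complete.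
- Fallback: a route that builds the isoxazole with C1 and C2 already attached and needs no carbanion. It sets out from oxime 3 and comes back at 12.
  - 4-(tert-Butyldimethylsilyloxy)benzaldehyde F1 (commercial) would be propargylated under Barbier conditions (propargyl bromide, Zn dust, THF/sat. aq. NH4Cl) to give racemic 1-[4-(tert-butyldimethylsilyloxy)phenyl]but-3-yn-1-ol F2.
  - Nitrile oxide 6, generated from 3 through 5 as in step 3 (NCS, DMF; Et3N), would be trapped by the terminal alkyne F2 in a Huisgen cycloaddition, which gives the 3,5-disubstituted isoxazole directly as racemic 1-[4-(tert-butyldimethylsilyloxy)phenyl]-2-{3-[(E)-2-(4-tert-butyldimethylsilyloxy-3-methoxyphenyl)ethenyl]isoxazol-5-yl}ethanol F3.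
  - Dess–Martin oxidation of F3 (CH2Cl2, NaHCO3, rt) would then give 12.
  - This detour also removes the dependence on the enol ester 4 and on steps 4 and 5.

**Step 10.**
- Risk: the acid may cleave the benzylic silyl ether at O1, after which O1 would close onto C5 and dehydration would give a dihydropyranone. Ionisation at C1 with elimination is a second path. Conversely, acid mild enough to spare the silyl ether may leave the conjugated vinylogous amide only partly hydrolysed.
- Fallback: a change of the O1 protecting group to one that tolerates stronger acid. It sets out from 13 and comes back at 17.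
  - Silylation with TBDPSCl, imidazole and DMAP in DMF would give the O1-tert-butyldiphenylsilyl ether of 13, F4.
  - Mo(CO)6 in MeCN/H2O at 80 °C would give the corresponding β-amino enone F5.
  - The hydrolysis could then be forced with 1 M aq. HCl in THF at rt to give the O1-tert-butyldiphenylsilyl bis-TBS diketone F6.
  - Tetrabutylammonium fluoride buffered with acetic acid in THF (0 °C to rt) would remove all three silyl groups to give 17.

**Step 11.**
- Risk: the aryl and the secondary alkyl silyl ethers may cleave at different rates, forcing long exposure to HF. During that time the liberated δ-hydroxy β-diketone may undergo cyclodehydration, or the C1 carbinol may ionise and racemise.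
- Fallback: a deprotection in two chemoselective stages. It sets out from 16 and comes back at 17.
  - KHF2 in MeOH at rt, which is selective for phenolic silyl ethers, would give the O1-mono-TBS diphenol, (1S,6E)-1-(tert-butyldimethylsilyloxy)-5-hydroxy-7-(4-hydroxy-3-methoxyphenyl)-1-(4-hydroxyphenyl)hepta-4,6-dien-3-one F7, in which the diketone still cannot be attacked by O1.
  - The single remaining Si–O bond would then be cut by a short, monitored exposure to Et3N·3HF in MeCN at 0 °C to give 17.

## Further compounds

F0 | step 7 | none | none
F1 | step 6 | 4-(tert-butyldimethylsilyloxy)benzaldehyde | O=Cc1ccc(O[Si](C)(C)C(C)(C)C)cc1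
F2 | step 6 | racemic 1-[4-(tert-butyldimethylsilyloxy)phenyl]but-3-yn-1-ol | C#CCC(O)c1ccc(O[Si](C)(C)C(C)(C)C)cc1
F3 | step 6 | racemic 1-[4-(tert-butyldimethylsilyloxy)phenyl]-2-{3-[(E)-2-(4-tert-butyldimethylsilyloxy-3-methoxyphenyl)ethenyl]isoxazol-5-yl}ethanol | COc1cc(/C=C/c2cc(CC(O)c3ccc(O[Si](C)(C)C(C)(C)C)cc3)on2)ccc1O[Si](C)(C)C(C)(C)C
F4 | step 10 | 5-[(2S)-2-(tert-butyldiphenylsilyloxy)-2-(4-tert-butyldimethylsilyloxyphenyl)ethyl]-3-[(E)-2-(4-tert-butyldimethylsilyloxy-3-methoxyphenyl)ethenyl]isoxazole | COc1cc(/C=C/c2cc(C[C@H](O[Si](c3ccccc3)(c4ccccc4)C(C)(C)C)c5ccc(O[Si](C)(C)C(C)(C)C)cc5)on2)ccc1O[Si](C)(C)C(C)(C)C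
F5 | step 10 | (1S,4Z,6E)-5-amino-1-(tert-butyldiphenylsilyloxy)-7-(4-tert-butyldimethylsilyloxy-3-methoxyphenyl)-1-(4-tert-butyldimethylsilyloxyphenyl)hepta-4,6-dien-3-one | COc1cc(/C=C/C(N)=C/C(=O)C[C@H](O[Si](c2ccccc2)(c3ccccc3)C(C)(C)C)c4ccc(O[Si](C)(C)C(C)(C)C)cc4)ccc1O[Si](C)(C)C(C)(C)C
F6 | step 10 | (1S,6E)-1-(tert-butyldiphenylsilyloxy)-5-hydroxy-7-(4-tert-butyldimethylsilyloxy-3-methoxyphenyl)-1-(4-tert-butyldimethylsilyloxyphenyl)hepta-4,6-dien-3-one (enol form) | COc1cc(/C=C/C(O)=C\C(=O)C[C@H](O[Si](c2ccccc2)(c3ccccc3)C(C)(C)C)c4ccc(O[Si](C)(C)C(C)(C)C)cc4)ccc1O[Si](C)(C)C(C)(C)C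
F7 | step 11 | (1S,6E)-1-(tert-butyldimethylsilyloxy)-5-hydroxy-7-(4-hydroxy-3-methoxyphenyl)-1-(4-hydroxyphenyl)hepta-4,6-dien-3-one (enol form) | COc1cc(/C=C/C(O)=C\C(=O)C[C@H](O[Si](C)(C)C(C)(C)C)c2ccc(O)cc2)ccc1O
A1 | alternative 1 | tris-TBS ether of the target, diketo tautomer of 16 | COc1cc(/C=C/C(=O)CC(=O)C[C@H](O[Si](C)(C)C(C)(C)C)c2ccc(O[Si](C)(C)C(C)(C)C)cc2)ccc1O[Si](C)(C)C(C)(C)C
A2 | alternative 1 | (S)-5-(tert-butyldimethylsilyloxy)-5-[4-(tert-butyldimethylsilyloxy)phenyl]-3-oxopentanoic acid | OC(=O)CC(=O)C[C@H](O[Si](C)(C)C(C)(C)C)c1ccc(O[Si](C)(C)C(C)(C)C)cc1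
A3 | alternative 1 | (E)-3-[4-(tert-butyldimethylsilyloxy)-3-methoxyphenyl]-1-(imidazol-1-yl)prop-2-en-1-one | COc1cc(/C=C/C(=O)n2ccnc2)ccc1O[Si](C)(C)C(C)(C)C
A4 | alternative 2 | C3 dithiane with O1 silylated and free C5 carbinol, (1S), both C5 epimers | COc1cc(/C=C/C(O)CC2(C[C@H](O[Si](C)(C)C(C)(C)C)c3ccc(O[Si](C)(C)C(C)(C)C)cc3)SCCCS2)ccc1O[Si](C)(C)C(C)(C)C
A5 | alternative 2 | (R)-2-[4-(tert-butyldimethylsilyloxy)phenyl]oxirane | CC(C)(C)[Si](C)(C)Oc1ccc([C@@H]2CO2)cc1
A6 | alternative 2 | racemic 2-[(E)-2-(4-tert-butyldimethylsilyloxy-3-methoxyphenyl)ethenyl]oxirane | COc1cc(/C=C/C2CO2)ccc1O[Si](C)(C)C(C)(C)C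
A7 | alternative 2 | 2-(tert-butyldimethylsilyl)-1,3-dithiane | CC(C)(C)[Si](C)(C)C1SCCCS1
A8 | alternative 3 | (1S)-1-hydroxy ketone with O5 triethylsilyl ether, both C5 epimers | COc1cc(/C=C/C(CC(=O)C[C@H](O)c2ccc(O[Si](C)(C)C(C)(C)C)cc2)O[Si](CC)(CC)CC)ccc1O[Si](C)(C)C(C)(C)C
A9 | alternative 3 | C1=C2 enone with O5 triethylsilyl ether, racemic at C5 | COc1cc(/C=C/C(CC(=O)/C=C/c2ccc(O[Si](C)(C)C(C)(C)C)cc2)O[Si](CC)(CC)CC)ccc1O[Si](C)(C)C(C)(C)C
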